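**Plan**
- Cuts: the side-chain O–Si bond (last). Then C4–C5, which opens the nine-membered ring O–C1–C10–C9–C8–C7–C6–C5–C4. Then O–C1 of the furanone (γ-hydroxy ynone), C8–O(acyl), C1–C2 (lactone + acetylide) and C8–C9 (acid chloride + zinc homoenolate). The butenolide is traced back to a 2-methylfuran whose methyl group is C5.
- Forward: furan ring (later the butenolide ring O/C6/C7/C11/C12) → chain C8–C9–C10–C1, stored as a temporary γ-lactone → C2–C4 by acetylide opening → C8 ester → furan oxidised to the (Z)-5-(bromomethylene)butenolide → furanone ring O/C1/C2/C3/C4 → nine-membered ring last.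
- Enabling feature: C4–C5 joins C-2 of a 3(2H)-furanone to the exocyclic end of a 5-ylidenebutenolide. Loss of C4–H turns ring O/C1–C4 into an aromatic furan-3-olate that is nucleophilic at C4. Attack at C5 of C5=C6–C7=C11–C12=O turns ring O/C6/C7/C11/C12 into an aromatic furan-2-olate. A bromine on C5 is the only helper and leaves in the same step.
- This one event closes the ring, builds the quaternary C4 and sets the (E)-C5=C6 alkene.
- Stereochemistry: C10 comes from the commercial (R)-zinc homoenolate and C8 from a CBS reduction. C4 is set in the key step by C8 (A(1,3) strain) and a potassium-bridged compact approach. The side-chain (Z)-alkene comes from syn-carbocupration, and (E)-C5=C6 is enforced by the ring.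

Key step: step 19

Remark (numbering): germacrane numbering of the target is used throughout. C1 = O-bearing sp2 carbon of the furanone, C2 = its CH, C3 = ketone, C4 = quaternary carbon, C5 = exocyclic CH. C6/C7/C11/C12 = γ/β/α/carbonyl carbons of the butenolide. C8 = CH–O(acyl), C9 = CH2, C10 = CH(CH3), C13 = CH2OAc. TBS = tert-butyldimethylsilyl, TBDPS = tert-butyldiphenylsilyl.

Remark (assumption): the alkynol 12 is used as the racemate, so 13–27 are epimer mixtures at C4. This has no consequence because C4 becomes planar in step 19. C6 in 21 and 23 and C5 in 29 are likewise left open in the SMILES.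

**Step 1**
Reactants: 1 ethyl acetoacetate; 2 1,3-dichloroacetone
Product: 4 ethyl 4-(chloromethyl)-2-methylfuran-3-carboxylate, via hydroxydihydrofuran 3 (not isolated)
Conditions: pyridine, 0 °C → rt; then TsOH·H2O (cat.), PhMe, 80 °C
Reagents that add atoms: none
Why: Feist–Bénary furan synthesis: the acetoacetate carbon adds to the ketone of 2, the enol oxygen displaces one chloride and acid removes water, which places CH3 (C5) on C6, CO2Et (C8) on C7 and CH2Cl (C13) on C11 and leaves C12–H free for step 13.

**Step 2**
Reactants: 4 ethyl 4-(chloromethyl)-2-methylfuran-3-carboxylate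
Product: 5 sodium 4-(hydroxymethyl)-2-methylfuran-3-carboxylate
Conditions: NaOH (2.1 equiv), H2O/THF, 60 °C; evaporation, drying
Reagents that add atoms: sodium hydroxide, [Na+].[OH-]
Why: Ester saponification and SN2 hydrolysis of the furylmethyl chloride run in the same pot, and isolation as the sodium salt keeps the two arms from closing to a lactone.

**Step 3**
Reactants: 5 sodium 4-(hydroxymethyl)-2-methylfuran-3-carboxylate
Product: 6 TBS 4-[(TBS-oxy)methyl]-2-methylfuran-3-carboxylate
Conditions: TBSCl (2.4 equiv), imidazole, DMF, rt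
Reagents that add atoms: tert-butyldimethylsilyl chloride, CC(C)(C)[Si](C)(C)Cl
Why: Routine imidazole-promoted silylation of alcohol and carboxylate, in which the silyl ester is wanted as the substrate of step 4.

**Step 4**
Reactants: 6 TBS 4-[(TBS-oxy)methyl]-2-methylfuran-3-carboxylate
Product: 7 4-[(TBS-oxy)methyl]-2-methylfuran-3-carbonyl chloride
Conditions: (COCl)2 (1.2 equiv), DMF (cat.), CH2Cl2, 0 °C → rt; evaporation, used crude
Reagents that add atoms: oxalyl chloride, O=C(Cl)C(=O)Cl
Why: Silyl esters react with the chloroiminium salt from oxalyl chloride and DMF to give acid chlorides (acyl substitution) without free HCl, so the primary silyl ether survives.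

**Step 5**
Reactants: 7 4-[(TBS-oxy)methyl]-2-methylfuran-3-carbonyl chloride; 8 (R)-(3-methoxy-2-methyl-3-oxopropyl)zinc bromide (commercial 0.5 M THF solution)
Product: 9 methyl (2S)-4-{4-[(TBS-oxy)methyl]-2-methylfuran-3-yl}-2-methyl-4-oxobutanoate
Conditions: Pd(PPh3)4 (3 mol %), THF, 0 °C → rt
Reagents that add atoms: none
Why: Negishi-type acylation: zerovalent palladium inserts into the C–Cl bond of 7, the zinc homoenolate transmetalates and reductive elimination gives the γ-keto ester, with the C10 stereocentre of 8 carried over because it is never enolised.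

**Step 6**
Reactants: 9 methyl (2S)-4-{4-[(TBS-oxy)methyl]-2-methylfuran-3-yl}-2-methyl-4-oxobutanoate
Product: 11 (3S,5S)-5-{4-[(TBS-oxy)methyl]-2-methylfuran-3-yl}-3-methyloxolan-2-one (cis-lactone; 8S,10S), via hydroxy ester 10 (not isolated)
Conditions: (R)-Me-CBS oxazaborolidine (15 mol %), BH3·SMe2 (0.7 equiv), THF, −30 °C; MeOH; then PPTS (cat.), PhMe, 60 °C
Reagents that add atoms: none
Why: Corey–Bakshi–Shibata reduction of an aryl alkyl ketone: the (R)-oxazaborolidine binds the ketone with the large furyl group turned away and delivers hydride to the face that gives (8S), after which the γ-hydroxy ester lactonises to the cis-lactone that protects O8 and activates C1.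

**Step 7**
Reactants: 12 (±)-but-3-yn-2-ol
Product: 13 (±)-3-(TBS-oxy)but-1-yne
Conditions: TBSCl, imidazole, CH2Cl2, rt
Reagents that add atoms: tert-butyldimethylsilyl chloride, CC(C)(C)[Si](C)(C)Cl
Why: Routine silylation, and the racemate suffices because this carbon (C4) becomes planar in step 19.

**Step 8**
Reactants: 13 (±)-3-(TBS-oxy)but-1-yne; 11 cis-lactone (8S,10S)
Product: 15 (1S,3S)-7-(TBS-oxy)-1-{4-[(TBS-oxy)methyl]-2-methylfuran-3-yl}-1-hydroxy-3-methyloct-5-yn-4-one (8S,10S; in equilibrium with its lactol), via lithium acetylide 14 (not isolated)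
Conditions: n-BuLi (1.0 equiv), THF, −78 °C; then 11, −78 °C; AcOH quench at −78 °C
Reagents that add atoms: n-butyllithium, [Li]CCCC (lithium of 14 only)
Why: 1,2-Addition of a lithium acetylide to a γ-lactone: the lithium lactolate is stable at −78 °C, so a single addition takes place and the cold quench releases the ynone and the free C8 hydroxyl with C8 and C10 unchanged.

**Step 9**
Reactants: 16 methyl 4-hydroxybut-2-ynoate
Product: 17 methyl 4-(TBDPS-oxy)but-2-ynoate
Conditions: TBDPSCl, imidazole, CH2Cl2, 0 °C → rt
Reagents that add atoms: tert-butyldiphenylsilyl chloride, CC(C)(C)[Si](Cl)(c1ccccc1)c1ccccc1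
Why: Routine silylation with a group that outlasts the TBS ethers in step 16.

**Step 10**
Reactants: 17 methyl 4-(TBDPS-oxy)but-2-ynoate
Product: 18 methyl (2Z)-4-(TBDPS-oxy)-3-methylbut-2-enoate
Conditions: Me2CuLi (from CuI + 2 MeLi, 1.2 equiv), THF, −78 °C; sat. aq NH4Cl at −78 °C
Reagents that add atoms: lithium dimethylcuprate, [Li+].C[Cu-]C
Why: Syn-carbocupration of an ynoate: methyl and copper add to the same side and cold protonation keeps the geometry, which puts CH2OSi cis to the ester, i.e. the (Z)-alkene.

**Step 11**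
Reactants: 18 methyl (2Z)-4-(TBDPS-oxy)-3-methylbut-2-enoate
Product: 19 (2Z)-4-(TBDPS-oxy)-3-methylbut-2-enoic acid
Conditions: LiOH·H2O, THF/MeOH/H2O, rt; then 1 M HCl to pH 4
Reagents that add atoms: lithium hydroxide, [Li+].[OH-]
Why: Ester saponification, in which the silyl ether keeps the cis acid from lactonising.

**Step 12**
Reactants: 15 hydroxy ynone (8S,10S); 19 (2Z)-4-(TBDPS-oxy)-3-methylbut-2-enoic acid
Product: 20 C8 (2Z)-4-(TBDPS-oxy)-3-methylbut-2-enoate of 15 (8S,10S)
Conditions: 2-methyl-6-nitrobenzoic anhydride (MNBA, 1.3 equiv), DMAP (0.2 equiv), Et3N, CH2Cl2, rt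
Reagents that add atoms: none
Why: Shiina esterification (mixed anhydride, acyl transfer by DMAP) acylates O8 with retention at C8 and drains the lactol form of 15 through its open hydroxy ketone.

**Step 13**
Reactants: 20 furan ynone ester
Product: 21 5-hydroxy-5-methylbutenolide (C12=O, C6(OH)CH3, C13–OTBS; 8S,10S)
Conditions: O2, tetraphenylporphyrin (cat.), visible light, i-Pr2NEt, CH2Cl2, −78 °C
Reagents that add atoms: dioxygen, O=O
Why: Furan photooxygenation: singlet oxygen adds [4+2] across C6/C12 of the electron-rich furan only, and the amine removes the sole bridgehead hydrogen (C12–H) in a Kornblum–DeLaMare-type opening, so the carbonyl arises at C12 and the hemiketal at C6 (both C6 epimers are used).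

**Step 14**
Reactants: 21 5-hydroxy-5-methylbutenolide
Product: 22 5-methylenebutenolide (C5H2=C6; 8S,10S)
Conditions: MsCl, Et3N, CH2Cl2, −20 → 0 °C
Reagents that add atoms: none
Why: Dehydration by mesylation of the hemiketal hydroxyl and E1-type loss through the oxygen-stabilised cation, in which only the C5 methyl group offers a proton, so the exocyclic alkene forms.

**Step 15**
Reactants: 22 5-methylenebutenolide
Product: 24 (Z)-5-(bromomethylene)butenolide (8S,10S), via dibromide 23 (not isolated)
Conditions: Br2 (1.0 equiv), CH2Cl2, −78 °C; then Et3N, −78 → 0 °C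
Reagents that add atoms: bromine, BrBr
Why: Electrophilic bromine addition to the enol-ester alkene, the most electron-rich π bond present, followed by dehydrobromination, in which bromine ends cis to the ring oxygen (Z) and away from the bulky C7 substituent.

**Step 16**
Reactants: 24 (Z)-5-(bromomethylene)butenolide
Product: 25 C4,C13-diol (γ-hydroxy ynone; TBDPS kept)
Conditions: 48 % aq HF, MeCN, 0 °C
Reagents that add atoms: none
Why: Acidic fluoride desilylation cleaves the two TBS ethers much faster than the TBDPS ether and does not touch the acid-stable bromoylidene lactone.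

**Step 17**
Reactants: 25 C4,C13-diol
Product: 26 2-methyl-3(2H)-furanone with free C13–OH (8S,10S; C4 labile)
Conditions: (4-CF3C6H4)3PAuCl (5 mol %), AgOTf (5 mol %), PhMe, rt
Reagents that add atoms: none
Why: Gold-catalysed cycloisomerisation of a γ-hydroxyalkynone to a 3(2H)-furanone (alkyne activation, net oxygen transfer to C3 and closure of O4 onto C1) runs under neutral conditions that spare the vinyl bromide and the esters.

**Step 18**
Reactants: 26 furanone alcohol
Product: 27 C13 acetate (cyclisation precursor; 8S,10S)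
Conditions: AcCl, 2,4,6-collidine, CH2Cl2, −78 → 0 °C
Reagents that add atoms: acetyl chloride, CC(=O)Cl
Why: Acetylation of the only hydroxyl group with a hindered base that neither enolises the furanone nor adds to the bromomethylene acceptor.

**Step 19**
Reactants: 27 C13 acetate (furanone + (Z)-bromomethylene butenolide)
Product: 30 O-TBDPS ether of the target (4S,5E,8S,10S), via potassium furan-3-olate 28 (not isolated), via potassium furan-2-olate 29 (not isolated)
Conditions: KHMDS (1.0 equiv), PhMe, 1 mM, −78 → 0 °C
Reagents that add atoms: potassium hexamethyldisilazide, [K+].C[Si](C)(C)[N-][Si](C)(C)C (potassium of 28 and 29 only)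
Why: Proposed new method: deprotonation at C4 aromatises the furanone to furan-3-olate 28, whose C4 adds to C5, the exocyclic end of C5=C6–C7=C11–C12=O (9-endo-trig through O, 10-endo-trig through carbon), to give furan-2-olate 29, which expels bromide and re-forms C5=C6. The closest known reaction type is nucleophilic vinylic substitution (addition–elimination) of stabilised enolates on β-halo enones and enoates, which also builds quaternary centres intermolecularly; new here are the vinylogous 5-(bromomethylene)butenolide acceptor and the medium-ring setting. Because 29 is an aromatic furan with a freely rotating C5–C6 single bond, the alkene geometry is fixed only when bromide leaves, and the nine-membered ring admits only C4 cis to C7, i.e. the (E)-alkene. C4 is controlled in two stages: A(1,3) strain between C13H2OAc and the C8 substituents keeps C8–H in the butenolide plane, so C9 and the tethered furanolate reach only one face of C5; and of the two staggered approaches allowed by the tether C8–C9–C10, the compact one (C3=C4 synclinal to C5=C6, O3 above the ring oxygen and next to Br) keeps K+ in contact with enolate oxygen, lactone oxygen and leaving bromide in toluene and gives (4S), whereas the extended one gives (4R). The (Z)-bromide is needed because the position on C5 cis to C7 must carry H to clear O8. C-attack is favoured over O-attack by the soft vinylogous acceptor, bromide leaves 29 far faster than the C13 acetate, and the dilution suppresses intermolecular coupling.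

**Step 20**
Reactants: 30 O-TBDPS ether of the target
Product: 31 target CNP0269057.1 (4S,5E,8S,10S; side chain 2Z)
Conditions: HF·pyridine, THF, 0 °C → rt
Reagents that add atoms: none
Why: Fluoride desilylation under mildly acidic conditions leaves the acetate, both esters and the enol lactone intact and disfavours lactonisation of the freed (Z)-γ-hydroxy enoate.

**Compound list**
1 | ethyl acetoacetate | CCOC(=O)CC(C)=O | starting material
2 | 1,3-dichloroacetone | ClCC(=O)CCl | starting material
3 | ethyl 4-(chloromethyl)-4-hydroxy-2-methyl-4,5-dihydrofuran-3-carboxylate | CCOC(=O)C1=C(C)OCC1(O)CCl | intermediate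
4 | ethyl 4-(chloromethyl)-2-methylfuran-3-carboxylate | CCOC(=O)c1c(C)occ1CCl | intermediate
5 | sodium 4-(hydroxymethyl)-2-methylfuran-3-carboxylate | [Na+].[O-]C(=O)c1c(C)occ1CO | intermediate
6 | TBS 4-[(TBS-oxy)methyl]-2-methylfuran-3-carboxylate | CC(C)(C)[Si](C)(C)OC(=O)c1c(C)occ1CO[Si](C)(C)C(C)(C)C | intermediate
7 | 4-[(TBS-oxy)methyl]-2-methylfuran-3-carbonyl chloride | ClC(=O)c1c(C)occ1CO[Si](C)(C)C(C)(C)C | intermediate
8 | (R)-(3-methoxy-2-methyl-3-oxopropyl)zinc bromide | COC(=O)[C@@H](C)C[Zn]Br | starting material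
9 | methyl (2S)-4-{4-[(TBS-oxy)methyl]-2-methylfuran-3-yl}-2-methyl-4-oxobutanoate | COC(=O)[C@@H](C)CC(=O)c1c(C)occ1CO[Si](C)(C)C(C)(C)C | intermediate
10 | methyl (2S,4S)-4-{4-[(TBS-oxy)methyl]-2-methylfuran-3-yl}-4-hydroxy-2-methylbutanoate | COC(=O)[C@@H](C)C[C@H](O)c1c(C)occ1CO[Si](C)(C)C(C)(C)C | intermediate
11 | (3S,5S)-5-{4-[(TBS-oxy)methyl]-2-methylfuran-3-yl}-3-methyloxolan-2-one | O=C1[C@@H](C)C[C@@H](c2c(C)occ2CO[Si](C)(C)C(C)(C)C)O1 | intermediate
12 | (±)-but-3-yn-2-ol | CC(O)C#C | starting material
13 | (±)-3-(TBS-oxy)but-1-yne | CC(C#C)O[Si](C)(C)C(C)(C)C | intermediate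
14 | lithium acetylide of 13 | [Li]C#CC(C)O[Si](C)(C)C(C)(C)C | intermediate
15 | hydroxy ynone (8S,10S; C4 epimers) | CC(O[Si](C)(C)C(C)(C)C)C#CC(=O)[C@@H](C)C[C@H](O)c1c(C)occ1CO[Si](C)(C)C(C)(C)C | intermediate
16 | methyl 4-hydroxybut-2-ynoate | COC(=O)C#CCO | starting material
17 | methyl 4-(TBDPS-oxy)but-2-ynoate | COC(=O)C#CCO[Si](c1ccccc1)(c1ccccc1)C(C)(C)C | intermediate
18 | methyl (2Z)-4-(TBDPS-oxy)-3-methylbut-2-enoate | COC(=O)/C=C(/C)CO[Si](c1ccccc1)(c1ccccc1)C(C)(C)C | intermediate
19 | (2Z)-4-(TBDPS-oxy)-3-methylbut-2-enoic acid | OC(=O)/C=C(/C)CO[Si](c1ccccc1)(c1ccccc1)C(C)(C)C | intermediate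
20 | furan ynone C8 ester (8S,10S) | CC(O[Si](C)(C)C(C)(C)C)C#CC(=O)[C@@H](C)C[C@@H](c1c(C)occ1CO[Si](C)(C)C(C)(C)C)OC(=O)/C=C(/C)CO[Si](c1ccccc1)(c1ccccc1)C(C)(C)C | intermediate
21 | 5-hydroxy-5-methylbutenolide (8S,10S; C6 epimers) | CC(O[Si](C)(C)C(C)(C)C)C#CC(=O)[C@@H](C)C[C@@H](C1=C(CO[Si](C)(C)C(C)(C)C)C(=O)OC1(C)O)OC(=O)/C=C(/C)CO[Si](c1ccccc1)(c1ccccc1)C(C)(C)C | intermediate
22 | 5-methylenebutenolide (8S,10S) | CC(O[Si](C)(C)C(C)(C)C)C#CC(=O)[C@@H](C)C[C@@H](C1=C(CO[Si](C)(C)C(C)(C)C)C(=O)OC1=C)OC(=O)/C=C(/C)CO[Si](c1ccccc1)(c1ccccc1)C(C)(C)C | intermediate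
23 | 5-bromo-5-(bromomethyl)butenolide | CC(O[Si](C)(C)C(C)(C)C)C#CC(=O)[C@@H](C)C[C@@H](C1=C(CO[Si](C)(C)C(C)(C)C)C(=O)OC1(Br)CBr)OC(=O)/C=C(/C)CO[Si](c1ccccc1)(c1ccccc1)C(C)(C)C | intermediate
24 | (Z)-5-(bromomethylene)butenolide (8S,10S) | CC(O[Si](C)(C)C(C)(C)C)C#CC(=O)[C@@H](C)C[C@@H](C1=C(CO[Si](C)(C)C(C)(C)C)C(=O)O/C1=C\Br)OC(=O)/C=C(/C)CO[Si](c1ccccc1)(c1ccccc1)C(C)(C)C | intermediate
25 | C4,C13-diol | CC(O)C#CC(=O)[C@@H](C)C[C@@H](C1=C(CO)C(=O)O/C1=C\Br)OC(=O)/C=C(/C)CO[Si](c1ccccc1)(c1ccccc1)C(C)(C)C | intermediate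
26 | furanone alcohol | CC1OC(=CC1=O)[C@@H](C)C[C@@H](C1=C(CO)C(=O)O/C1=C\Br)OC(=O)/C=C(/C)CO[Si](c1ccccc1)(c1ccccc1)C(C)(C)C | intermediate
27 | furanone acetate (cyclisation precursor) | CC1OC(=CC1=O)[C@@H](C)C[C@@H](C1=C(COC(C)=O)C(=O)O/C1=C\Br)OC(=O)/C=C(/C)CO[Si](c1ccccc1)(c1ccccc1)C(C)(C)C | intermediate
28 | potassium furan-3-olate of 27 | Cc1oc(cc1[O-])[C@@H](C)C[C@@H](C1=C(COC(C)=O)C(=O)O/C1=C\Br)OC(=O)/C=C(/C)CO[Si](c1ccccc1)(c1ccccc1)C(C)(C)C.[K+] | intermediate
29 | macrocyclic potassium furan-2-olate (C5HBr) | CC(=O)OCc1c2c(oc1[O-])C(Br)[C@]3(C)OC(=CC3=O)[C@@H](C)C[C@@H]2OC(=O)/C=C(/C)CO[Si](c4ccccc4)(c4ccccc4)C(C)(C)C.[K+] | intermediate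
30 | O-TBDPS ether of the target | CC(=O)OCC1=C2/C(=C\[C@]3(C)OC(=CC3=O)[C@@H](C)C[C@@H]2OC(=O)/C=C(/C)CO[Si](c4ccccc4)(c4ccccc4)C(C)(C)C)OC1=O | intermediate
31 | CNP0269057.1 | CC(=O)OCC1=C2/C(=C\[C@]3(C)OC(=CC3=O)[C@@H](C)C[C@@H]2OC(=O)/C=C(/C)CO)OC1=O | target

Total step count: 20.
Longest linear sequence: 16 steps (steps 1–6, 8, 12–20).

**Steps most likely to fail**

1. Step 19. The planar furanolate may be attacked on the wrong face, because the C10 methyl group prefers the extended approach in which C10–H eclipses C1=C2. Ring closure may also lose out to O-attack or intermolecular coupling.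
   Fallback: the facial choice is taken from the substrate and given to a chiral cation. Compound 27 is cyclised under solid–liquid phase-transfer conditions: Cs2CO3, toluene, −20 °C, 10 mol % N-(9-anthracenylmethyl)cinchonidinium bromide or its cinchonine-derived pseudo-enantiomer. This is the known catalytic enantioselective nucleophilic vinylic substitution of stabilised enolates on β-halo acceptors. The enolate is then present only in catalytic amount, which also acts as pseudo-dilution. The fallback sets out from 27, comes back at 30 and makes no new compound (F0).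

2. Step 15. Bromine may also add to the side-chain enoate or the ynone, and the elimination may give a mixture of alkene isomers.
   Fallback: the dibromide is avoided. Compound 22 is treated with NBS in THF/H2O at 0 °C. Bromonium attack then goes only to the enol-ester alkene, because only there does an oxygen-stabilised cation result, and water gives the 5-(bromomethyl)-5-hydroxybutenolide F1. Dehydration of the hemiketal as in step 14 (MsCl, Et3N) then gives the more stable (Z)-bromide. The fallback sets out from 22 and comes back at 24.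

3. Step 8. A second acetylide may add, the lactone may enolise with loss of configuration at C10, and conversion may stay incomplete.
   Fallback: lactone 11 is opened with MeNH(OMe)·HCl and i-PrMgCl to the hydroxy Weinreb amide F2. O8 is silylated (TESCl, imidazole) to the triethylsilyl ether F3. Acetylide 14 is added to the amide, where the chelate stops the reaction at single addition, to give the triethylsilyl-protected ynone F4. The triethylsilyl group is then removed selectively (PPTS, MeOH, 0 °C). The fallback sets out from 11 and comes back at 15.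

**Further compounds**
F0 | step 19 | none | none
F1 | step 15 | 5-(bromomethyl)-5-hydroxybutenolide (8S,10S; C6 epimers) | CC(O[Si](C)(C)C(C)(C)C)C#CC(=O)[C@@H](C)C[C@@H](C1=C(CO[Si](C)(C)C(C)(C)C)C(=O)OC1(O)CBr)OC(=O)/C=C(/C)CO[Si](c1ccccc1)(c1ccccc1)C(C)(C)C
F2 | step 8 | (2S,4S)-4-{4-[(TBS-oxy)methyl]-2-methylfuran-3-yl}-4-hydroxy-N-methoxy-N,2-dimethylbutanamide | CON(C)C(=O)[C@@H](C)C[C@H](O)c1c(C)occ1CO[Si](C)(C)C(C)(C)C
F3 | step 8 | O8-triethylsilyl ether of F2 | CON(C)C(=O)[C@@H](C)C[C@H](O[Si](CC)(CC)CC)c1c(C)occ1CO[Si](C)(C)C(C)(C)C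
F4 | step 8 | O8-triethylsilyl ether of 15 | CC(O[Si](C)(C)C(C)(C)C)C#CC(=O)[C@@H](C)C[C@H](O[Si](CC)(CC)CC)c1c(C)occ1CO[Si](C)(C)C(C)(C)C
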